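There were 3 questions on Saturday's flask. The readings bear directly on the first, so I reckoned that one by hand.

the same everywhere: solid substrate 10 mM
- Saturday's: gas phase 2 mM (held); protic impurity 1 mM; the very flask that is asked about, followed so far
- flask: gas phase 2.0 mM (held); protic impurity 1.00 mM; time 6.0 d

Saturday's run (percent of the solid substrate charged)

| time / h | target / % | solid substrate / % |
|---|---|---|
| 8.00 | 0 | 70.7 |
| 15.0 | 1.8 | 54.4 |
| 20.0 | 4.2 | 46.2 |
| 30.0 | 6.4 | 36.0 |

(readings scatter by 0.5 percentage points)

- as a solid, counted per litre of solution: solid substrate
- at the start none of the gas phase is in solution
- at the start none of the solid substrate is in solution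

- summer: doubling the dissolution coefficient of the solid substrate, all else as stated
- autumn: doubling the solubility of the solid substrate, all else as stated
- dawn: doubling the saturation concentration of gas phase, all else as stated
- dusk: doubling the transfer coefficient of the gas phase, all else as stated

1. target at 6.0 d, in percent of the solid substrate charged
2. the change that raises the amount of target at 6.0 d, in percent of the solid substrate charged most ("none" if none brings more than 2 percentage points) (summer / autumn / dawn / dusk / none)
3. amount of target at 6.0 d, in percent of the solid substrate charged, after dusk

By 30.0 h the solid substrate had lost ten times what had become target, so supply ran well ahead of product, and I integrated a constant rate, a zero-order line. For a ceiling I took the stretch from 15.0 h to 20.0 h, at 0.00480 h⁻¹ of the charge, and carried it from the last reading to 6.0 d, which gave 61.1%. For a floor I took the next stretch, from 20.0 h to 30.0 h, which read 0.00220 h⁻¹ of the charge and, carried the same way, gave 31.5%. Both stretches share the reading at 20.0 h, whose scatter of 0.5 percentage points pushes them opposite ways, so I tightened by stepping over it. That gave the target pace, the share of the charge turned into target per hour after the lag, taken from 15.0 h to 30.0 h: 0.00307 h⁻¹. Run back to zero, this line put the lag at 9.13 h, and run forward it gave 41.4%.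

The forecast gave 42%, named dawn as the best change, and gave 49% after dusk. Its ground for the first was this: “Extrapolating over 135 h, with slight slowing once the solid is gone, gives about 42%.” That figure lay inside my bracket, 0.60 points above my line.

The flask gave 44.1%, inside the bracket and 2.7 points above my line, with dawn the best change at a gain of 13 points, and 49.3% after dusk.

    gas phase ⇌ dissolved gas, rate k1*(csat - [dissolved gas]) (kL = 0.00105 min⁻¹)
    starting material + dissolved gas → target (k = 0.101 L mol⁻¹ min⁻¹)
    dissolved gas + target → over-reacted product (k = 0.0190 L mol⁻¹ min⁻¹)
    solid substrate ⇌ starting material, rate k4*(cs4 - [starting material]) while solid is left; crystals form when [starting material] > cs4 (solubility = 6.70 mM, k = 0.00119 min⁻¹)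
    target ⇌ isomer of the product (K = 0.109, k = 6.16 × 10⁻⁴ min⁻¹)
    starting material + protic impurity → quenched substrate (k = 0.0910 L mol⁻¹ min⁻¹)

At 6.00 d target was still being made 3.30 times faster than it was used up, each step taken net. Over the 135 h after my lag this flask averaged 0.00327 h⁻¹ of the charge, against the target pace of 0.00307 h⁻¹. For the same flask read at 2.5 d the pace gives 15.6%, and it stood at 17.9%.

The readings were generated by integration with made-up constants; the scatter is artificial.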